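**Plan**

Target ring numbering used below: C1 = quaternary carbinol carbon (bears CH2OBz), C2 and C5 = benzoyloxy carbons, C3=C4 = alkene, C6 = secondary carbinol carbon.
The retrosynthesis cuts C2–C3 and C4–C5 together. The ring segment O–C2–C3=C4–C5–O is a furan (its C2/C5 and ring oxygen; its C3/C4 become C1/C6) spanned by an acetylene unit, delivered as (Z)-1,2-bis(phenylsulfonyl)ethene; the sulfonyl groups are helpers lost in step 6.
Forward, one [4+2] event closes the carbocycle as a meso 7-oxanorbornene. The oxygen bridge is a temporary ring that makes the later steps exo-selective and ends as the C5 oxygen.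
C6 and C1 are oxygenated from the exo face (OsO4, then sulfur-ylide addition to the C1 ketone). The absolute configuration comes from a catalytic enantiotopic-group-selective silylation of the meso diol.
The cis C2/C5 relationship forced by the cycloaddition is turned into trans when the C1 benzoate opens the bridge at C2 with inversion, which also puts that benzoyl group on O-2. Benzoylation of O-5 and desilylation finish the route.

Key step: step 1

Assumption: the sense of enantiotopic-group selection in step 3 is taken from the behaviour of this catalyst class with simple cyclic cis-1,2-diols and is not established for diol 4. The catalyst enantiomer that silylates the C-2 hydroxyl of 4 is meant; its antipode would be used should the sense be opposite.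

**Route**

Step 1
Reactants: 1 furan; 2 (Z)-1,2-bis(phenylsulfonyl)ethene
Product: 3 meso-(1R,4S,5R,6S)-5,6-bis(phenylsulfonyl)-7-oxabicyclo[2.2.1]hept-2-ene (both sulfonyl groups endo)
Conditions: furan (10 equiv), CH2Cl2, rt, dark, 3 d
Reagents that add atoms: none
Why: A concerted, suprafacial normal-demand [4+2] cycloaddition between the s-cis diene locked in the furan ring and the doubly sulfonyl-activated alkene forms the two C–C bonds that become C2–C3 and C4–C5 of the target. The closest known reaction type is the Diels–Alder reaction of furans with cis-1,2-bis(arylsulfonyl)ethenes used as acetylene equivalents. The six-membered carbocycle closes by intermolecular [4+2] cycloaddition, and the furan oxygen is left as a one-atom bridge across the two new allylic carbons (future C2 and C5). The two bridgehead stereocentres are cis by necessity (addition across one face of a cyclic diene), the two sulfonyl-bearing carbons are cis because the Z geometry of the dienophile is retained, and the endo orientation follows the Alder rule; since both partners are symmetric the adduct is meso, so no facial or enantioselectivity is needed here. The step only needs full conversion against cycloreversion, which the high reactivity of the bis-sulfone at room temperature and the excess of furan should secure; an exo,exo adduct would also be meso and would converge in step 6.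

Step 2
Reactants: 3 meso-(1R,4S,5R,6S)-5,6-bis(phenylsulfonyl)-7-oxabicyclo[2.2.1]hept-2-ene
Product: 4 meso-(1R,2R,3S,4S,5R,6S)-5,6-bis(phenylsulfonyl)-7-oxabicyclo[2.2.1]heptane-2,3-diol (both hydroxyls exo)
Conditions: OsO4 (2 mol %), NMO, acetone/H2O, rt
Reagents that add atoms: osmium tetroxide O=[Os](=O)(=O)=O (catalytic oxygen carrier); N-methylmorpholine N-oxide C[N+]1([O-])CCOCC1; water O
Why: Catalytic osmium tetroxide dihydroxylation adds suprafacially to the strained alkene from the exo face (the face of the oxygen bridge; the endo face is screened by the two endo sulfonyl groups), so both new carbinol centres carry exo hydroxyls (one becomes the C6 hydroxyl of the target) and the product stays meso.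

Step 3
Reactants: 4 meso-(1R,2R,3S,4S,5R,6S)-5,6-bis(phenylsulfonyl)-7-oxabicyclo[2.2.1]heptane-2,3-diol
Product: 5 (1S,2R,3R,4R,5S,6R)-3-[(tert-butyldimethylsilyl)oxy]-5,6-bis(phenylsulfonyl)-7-oxabicyclo[2.2.1]heptan-2-ol
Conditions: TBSCl (2 equiv), i-Pr2NEt, (R)-N-[(S)-3,3-dimethylbutan-2-yl]-3,3-dimethyl-2-{[(1-methylimidazol-2-yl)methyl]amino}butanamide (30 mol %), THF, −30 °C
Reagents that add atoms: tert-butyldimethylsilyl chloride CC(C)(C)[Si](C)(C)Cl
Why: Enantiotopic-group-selective silylation of a meso cis-1,2-diol by a chiral amino-acid-based N-methylimidazole catalyst (hydrogen-bond binding of the diol, Lewis-base activation of the silyl chloride) should silylate only the hydroxyl on the R-configured carbinol carbon (C-2 of 4, future C6 of the target), which fixes the absolute configuration of the whole series and protects that oxygen to the end.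

Step 4
Reactants: 5 (1S,2R,3R,4R,5S,6R)-3-[(tert-butyldimethylsilyl)oxy]-5,6-bis(phenylsulfonyl)-7-oxabicyclo[2.2.1]heptan-2-ol
Product: 6 (1S,3S,4R,5S,6R)-3-[(tert-butyldimethylsilyl)oxy]-5,6-bis(phenylsulfonyl)-7-oxabicyclo[2.2.1]heptan-2-one
Conditions: 1,1,1-triacetoxy-1,1-dihydro-1,2-benziodoxol-3(1H)-one (DMP), CH2Cl2, 0 °C to rt
Reagents that add atoms: none
Why: Neutral periodinane oxidation converts the remaining secondary alcohol into the ketone (future C1) without base, so the α-silyloxy centre is not epimerised and no enolate is formed that could expel the bridge oxygen.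

Step 5
Reactants: 6 (1S,3S,4R,5S,6R)-3-[(tert-butyldimethylsilyl)oxy]-5,6-bis(phenylsulfonyl)-7-oxabicyclo[2.2.1]heptan-2-one
Product: 7 (1S,2S,3S,4R,5S,6R)-3-[(tert-butyldimethylsilyl)oxy]-5,6-bis(phenylsulfonyl)spiro[7-oxabicyclo[2.2.1]heptane-2,2'-oxirane] (oxirane oxygen endo, oxirane CH2 exo)
Conditions: Me3S+ I− (2.2 equiv), n-BuLi (2.0 equiv), THF, −10 °C, then 6, −10 °C to rt
Reagents that add atoms: trimethylsulfonium iodide C[S+](C)C.[I-]
Why: In this Corey–Chaykovsky epoxidation the sulfonium ylide adds irreversibly to the carbonyl from the exo face (the endo face is blocked by the C-6 endo sulfonyl group), so the new CH2 is exo and the oxygen endo, which sets the quaternary carbinol centre (target C1) with its oxygen trans to the neighbouring silyloxy group.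

Step 6
Reactants: 7 (1S,2S,3S,4R,5S,6R)-3-[(tert-butyldimethylsilyl)oxy]-5,6-bis(phenylsulfonyl)spiro[7-oxabicyclo[2.2.1]heptane-2,2'-oxirane]
Product: 8 (1R,2S,3S,4S)-3-[(tert-butyldimethylsilyl)oxy]spiro[7-oxabicyclo[2.2.1]hept-5-ene-2,2'-oxirane]
Conditions: 6% Na/Hg, NaH2PO4, MeOH/THF, −20 °C
Reagents that add atoms: none
Why: Reductive elimination of the vicinal bis-sulfone by sodium amalgam (electron transfer, loss of two benzenesulfinate ions) unveils the C5=C6 double bond (target C3=C4), the standard release of the alkene from bis-sulfonyl acetylene equivalents on this bicyclic skeleton, while the phosphate buffer keeps the epoxide and the silyl ether intact.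

Step 7
Reactants: 8 (1R,2S,3S,4S)-3-[(tert-butyldimethylsilyl)oxy]spiro[7-oxabicyclo[2.2.1]hept-5-ene-2,2'-oxirane]
Product: 9 [(1R,2S,3S,4S)-2-(benzoyloxy)-3-[(tert-butyldimethylsilyl)oxy]-7-oxabicyclo[2.2.1]hept-5-en-2-yl]methyl benzoate (2-benzoyloxy endo; CH2OBz and silyloxy exo)
Conditions: Bz2O (1.5 equiv), Bu4N+ PhCO2− (10 mol %), toluene, 80 °C
Reagents that add atoms: benzoic anhydride O=C(OC(=O)c1ccccc1)c1ccccc1
Why: In this carboxylate-catalysed addition of an anhydride to an epoxide, benzoate opens the oxirane by SN2 attack at the exo CH2, and the endo tertiary alkoxide so formed is acylated by the anhydride and releases benzoate again, so both oxygens are benzoylated without touching the configuration of the quaternary carbon.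

Step 8
Reactants: 9 [(1R,2S,3S,4S)-2-(benzoyloxy)-3-[(tert-butyldimethylsilyl)oxy]-7-oxabicyclo[2.2.1]hept-5-en-2-yl]methyl benzoate
Product: 11 [(1S,2S,5S,6S)-2-(benzoyloxy)-6-[(tert-butyldimethylsilyl)oxy]-1,5-dihydroxycyclohex-3-en-1-yl]methyl benzoate, via silylated dioxolanylium triflate 10 (not isolated)
Conditions: TMSOTf (1.2 equiv), CH2Cl2, −40 to 0 °C; aq. citric acid/THF, 0 °C; then Et3N (cat.), CH2Cl2, rt
Reagents that add atoms: water O
Why: Silylation of the bridge oxygen makes the allylic C1–O7 bond a leaving group and the carbonyl oxygen of the endo (trans-disposed) tertiary benzoate attacks C-1 from the rear, as in the acyloxy-assisted acid cleavage of 7-oxanorbornanes, so that this carbon (target C2) is inverted to give the cis-fused dioxolanylium ion 10 while the bridge oxygen stays on C-4 (target C5) with retention; hydrolysis and the amine-promoted acyl shift from the tertiary to the secondary oxygen should then leave the benzoate on O-2 and the tertiary hydroxyl free.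

Step 9
Reactants: 11 [(1S,2S,5S,6S)-2-(benzoyloxy)-6-[(tert-butyldimethylsilyl)oxy]-1,5-dihydroxycyclohex-3-en-1-yl]methyl benzoate
Product: 12 [(1S,2S,5S,6S)-2,5-bis(benzoyloxy)-6-[(tert-butyldimethylsilyl)oxy]-1-hydroxycyclohex-3-en-1-yl]methyl benzoate
Conditions: BzCl (1.5 equiv), pyridine, DMAP (cat.), CH2Cl2, 0 °C to rt
Reagents that add atoms: benzoyl chloride O=C(Cl)c1ccccc1
Why: Pyridine/DMAP acylation should benzoylate only the secondary allylic hydroxyl at C-5, since the tertiary C-1 hydroxyl is too hindered to react under these conditions.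

Step 10
Reactants: 12 [(1S,2S,5S,6S)-2,5-bis(benzoyloxy)-6-[(tert-butyldimethylsilyl)oxy]-1-hydroxycyclohex-3-en-1-yl]methyl benzoate
Product: 13 [(1R,2S,5S,6S)-2,5-bis(benzoyloxy)-1,6-dihydroxycyclohex-3-en-1-yl]methyl benzoate (target)
Conditions: HF·pyridine, THF/pyridine, 0 °C to rt
Reagents that add atoms: none
Why: Fluoride cleaves the Si–O bond of the secondary silyl ether under mildly acidic conditions, which avoids base-induced benzoyl migration between the cis O-5 and O-6 and releases the target.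

**Compound list**

1 | furan | c1ccoc1 | starting material
2 | (Z)-1,2-bis(phenylsulfonyl)ethene | O=S(=O)(/C=C\S(=O)(=O)c1ccccc1)c1ccccc1 | starting material
3 | meso-(1R,4S,5R,6S)-5,6-bis(phenylsulfonyl)-7-oxabicyclo[2.2.1]hept-2-ene (sulfonyl groups endo) | O1[C@H]2C=C[C@@H]1[C@H](S(=O)(=O)c1ccccc1)[C@@H]2S(=O)(=O)c1ccccc1 | intermediate
4 | meso-(1R,2R,3S,4S,5R,6S)-5,6-bis(phenylsulfonyl)-7-oxabicyclo[2.2.1]heptane-2,3-diol (hydroxyls exo, sulfonyl groups endo) | O1[C@H]2[C@@H](O)[C@@H](O)[C@@H]1[C@H](S(=O)(=O)c1ccccc1)[C@@H]2S(=O)(=O)c1ccccc1 | intermediate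
5 | (1S,2R,3R,4R,5S,6R)-3-[(tert-butyldimethylsilyl)oxy]-5,6-bis(phenylsulfonyl)-7-oxabicyclo[2.2.1]heptan-2-ol | O1[C@H]2[C@@H](O)[C@@H](O[Si](C)(C)C(C)(C)C)[C@@H]1[C@H](S(=O)(=O)c1ccccc1)[C@@H]2S(=O)(=O)c1ccccc1 | intermediate
6 | (1S,3S,4R,5S,6R)-3-[(tert-butyldimethylsilyl)oxy]-5,6-bis(phenylsulfonyl)-7-oxabicyclo[2.2.1]heptan-2-one | O1[C@H]2C(=O)[C@@H](O[Si](C)(C)C(C)(C)C)[C@@H]1[C@H](S(=O)(=O)c1ccccc1)[C@@H]2S(=O)(=O)c1ccccc1 | intermediate
7 | (1S,2S,3S,4R,5S,6R)-3-[(tert-butyldimethylsilyl)oxy]-5,6-bis(phenylsulfonyl)spiro[7-oxabicyclo[2.2.1]heptane-2,2'-oxirane] (oxirane oxygen endo) | O1[C@H]2[C@@]3(CO3)[C@@H](O[Si](C)(C)C(C)(C)C)[C@@H]1[C@H](S(=O)(=O)c1ccccc1)[C@@H]2S(=O)(=O)c1ccccc1 | intermediate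
8 | (1R,2S,3S,4S)-3-[(tert-butyldimethylsilyl)oxy]spiro[7-oxabicyclo[2.2.1]hept-5-ene-2,2'-oxirane] | O1[C@H]2[C@@]3(CO3)[C@@H](O[Si](C)(C)C(C)(C)C)[C@@H]1C=C2 | intermediate
9 | [(1R,2S,3S,4S)-2-(benzoyloxy)-3-[(tert-butyldimethylsilyl)oxy]-7-oxabicyclo[2.2.1]hept-5-en-2-yl]methyl benzoate | O1[C@H]2[C@@](OC(=O)c3ccccc3)(COC(=O)c3ccccc3)[C@@H](O[Si](C)(C)C(C)(C)C)[C@@H]1C=C2 | intermediate
10 | ring-opened cyclohexene carrying a cis-fused 2-phenyl-1,3-dioxolan-2-ylium ring across O-1/O-2 (face opposite to the former bridge), 5-O-trimethylsilyl, 6-O-TBS and CH2OBz; triflate salt | O=C(OC[C@@]12OC(c3ccccc3)=[O+][C@H]2C=C[C@H](O[Si](C)(C)C)[C@@H]1O[Si](C)(C)C(C)(C)C)c1ccccc1.[O-]S(=O)(=O)C(F)(F)F | intermediate (not isolated)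
11 | [(1S,2S,5S,6S)-2-(benzoyloxy)-6-[(tert-butyldimethylsilyl)oxy]-1,5-dihydroxycyclohex-3-en-1-yl]methyl benzoate | O=C(OC[C@]1(O)[C@@H](OC(=O)c2ccccc2)C=C[C@H](O)[C@@H]1O[Si](C)(C)C(C)(C)C)c1ccccc1 | intermediate
12 | [(1S,2S,5S,6S)-2,5-bis(benzoyloxy)-6-[(tert-butyldimethylsilyl)oxy]-1-hydroxycyclohex-3-en-1-yl]methyl benzoate | O=C(OC[C@]1(O)[C@@H](OC(=O)c2ccccc2)C=C[C@H](OC(=O)c2ccccc2)[C@@H]1O[Si](C)(C)C(C)(C)C)c1ccccc1 | intermediate
13 | [(1R,2S,5S,6S)-2,5-bis(benzoyloxy)-1,6-dihydroxycyclohex-3-en-1-yl]methyl benzoate | O=C(OC[C@]1(O)[C@@H](OC(=O)c2ccccc2)C=C[C@H](OC(=O)c2ccccc2)[C@@H]1O)c1ccccc1 | target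

**Totals**

Total step count: 10. Longest linear sequence: 10 steps (from furan 1 and bis-sulfone 2).

**Steps most likely to fail**

1. Step 8 (opening of the oxygen bridge with inversion). Unassisted ionisation at the other bridgehead, or loss of the tertiary benzoate, followed by dehydration toward an arene, may outrun the anchimerically assisted cleavage. The fallback leaves the route at ketone 6 and returns at 12; it sets the C1/C2 centres by osmylation instead of by inversion. Wittig methylenation of 6 (Ph3PCH3Br, KHMDS, THF, −78 to 0 °C) should give (1S,3R,4R,5S,6R)-3-[(tert-butyldimethylsilyl)oxy]-2-methylidene-5,6-bis(phenylsulfonyl)-7-oxabicyclo[2.2.1]heptane F1. Sodium amalgam as in step 6 should then give (1R,3R,4S)-3-[(tert-butyldimethylsilyl)oxy]-2-methylidene-7-oxabicyclo[2.2.1]hept-5-ene F2. With the zerovalent palladium catalyst Pd(PPh3)4 and benzoic acid in THF, the doubly allylic bridgehead C–O bond should ionise and benzoate should add at the exocyclic CH2 terminus. This gives the conjugated dienol [(5S,6R)-6-[(tert-butyldimethylsilyl)oxy]-5-hydroxycyclohexa-1,3-dien-1-yl]methyl benzoate F3, with the bridge oxygen kept on C5. OsO4/NMO should dihydroxylate the trisubstituted alkene anti to the neighbouring silyloxy group to give [(1S,2S,5S,6S)-6-[(tert-butyldimethylsilyl)oxy]-1,2,5-trihydroxycyclohex-3-en-1-yl]methyl benzoate F4. BzCl (2.2 equiv), pyridine and DMAP should benzoylate the two secondary allylic hydroxyls and give 12.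

2. Step 3 (desymmetrising silylation). Discrimination between the two enantiotopic hydroxyls may be poor, or both may be silylated. The fallback leaves the route at meso diol 4 and returns at 6; it uses an oxidative instead of a silylative desymmetrisation. Enantiotopic-group-selective oxidation with NBS, K2CO3, Cu(OTf)2 and 2,2'-isopropylidenebis(4-phenyl-2-oxazoline) (the enantiomer that leads to the 3S ketone) in CHCl3 should give (1S,3S,4R,5S,6R)-3-hydroxy-5,6-bis(phenylsulfonyl)-7-oxabicyclo[2.2.1]heptan-2-one F5. Immediate silylation (TBSOTf, 2,6-lutidine, CH2Cl2, −78 °C) should give 6.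

3. Step 5 (ylide addition to the ketone). Enolisation of 6 toward C-3 with β-elimination of the bridge oxygen, or slow addition beside the bulky silyl ether, may compete. The fallback leaves the route at 6 and returns at 9; it uses a non-basic hydroxymethyl anion equivalent and also bypasses steps 6 and 7. Addition of (i-PrO)Me2SiCH2MgCl with CeCl3 (THF, −78 °C, exo attack) should give (1S,2S,3S,4R,5S,6R)-3-[(tert-butyldimethylsilyl)oxy]-2-{[dimethyl(propan-2-yloxy)silyl]methyl}-5,6-bis(phenylsulfonyl)-7-oxabicyclo[2.2.1]heptan-2-ol F6. Tamao oxidation (H2O2, KF, KHCO3, MeOH/THF) should give (1S,2S,3S,4R,5S,6R)-3-[(tert-butyldimethylsilyl)oxy]-2-(hydroxymethyl)-5,6-bis(phenylsulfonyl)-7-oxabicyclo[2.2.1]heptan-2-ol F7. Sodium amalgam as in step 6 should give (1R,2S,3S,4S)-3-[(tert-butyldimethylsilyl)oxy]-2-(hydroxymethyl)-7-oxabicyclo[2.2.1]hept-5-en-2-ol F8. Benzoylation of the primary and the tertiary hydroxyl (BzCl, DMAP, pyridine, 60 °C) should give 9.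

**Further compounds**

F1 | step 8 | (1S,3R,4R,5S,6R)-3-[(tert-butyldimethylsilyl)oxy]-2-methylidene-5,6-bis(phenylsulfonyl)-7-oxabicyclo[2.2.1]heptane | O1[C@H]2C(=C)[C@@H](O[Si](C)(C)C(C)(C)C)[C@@H]1[C@H](S(=O)(=O)c1ccccc1)[C@@H]2S(=O)(=O)c1ccccc1
F2 | step 8 | (1R,3R,4S)-3-[(tert-butyldimethylsilyl)oxy]-2-methylidene-7-oxabicyclo[2.2.1]hept-5-ene | O1[C@H]2C(=C)[C@@H](O[Si](C)(C)C(C)(C)C)[C@@H]1C=C2
F3 | step 8 | [(5S,6R)-6-[(tert-butyldimethylsilyl)oxy]-5-hydroxycyclohexa-1,3-dien-1-yl]methyl benzoate | O=C(OCC1=CC=C[C@H](O)[C@@H]1O[Si](C)(C)C(C)(C)C)c1ccccc1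
F4 | step 8 | [(1S,2S,5S,6S)-6-[(tert-butyldimethylsilyl)oxy]-1,2,5-trihydroxycyclohex-3-en-1-yl]methyl benzoate | O=C(OC[C@]1(O)[C@@H](O)C=C[C@H](O)[C@@H]1O[Si](C)(C)C(C)(C)C)c1ccccc1
F5 | step 3 | (1S,3S,4R,5S,6R)-3-hydroxy-5,6-bis(phenylsulfonyl)-7-oxabicyclo[2.2.1]heptan-2-one | O1[C@H]2C(=O)[C@@H](O)[C@@H]1[C@H](S(=O)(=O)c1ccccc1)[C@@H]2S(=O)(=O)c1ccccc1
F6 | step 5 | (1S,2S,3S,4R,5S,6R)-3-[(tert-butyldimethylsilyl)oxy]-2-{[dimethyl(propan-2-yloxy)silyl]methyl}-5,6-bis(phenylsulfonyl)-7-oxabicyclo[2.2.1]heptan-2-ol | O1[C@H]2[C@@](O)(C[Si](C)(C)OC(C)C)[C@@H](O[Si](C)(C)C(C)(C)C)[C@@H]1[C@H](S(=O)(=O)c1ccccc1)[C@@H]2S(=O)(=O)c1ccccc1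
F7 | step 5 | (1S,2S,3S,4R,5S,6R)-3-[(tert-butyldimethylsilyl)oxy]-2-(hydroxymethyl)-5,6-bis(phenylsulfonyl)-7-oxabicyclo[2.2.1]heptan-2-ol | O1[C@H]2[C@@](O)(CO)[C@@H](O[Si](C)(C)C(C)(C)C)[C@@H]1[C@H](S(=O)(=O)c1ccccc1)[C@@H]2S(=O)(=O)c1ccccc1
F8 | step 5 | (1R,2S,3S,4S)-3-[(tert-butyldimethylsilyl)oxy]-2-(hydroxymethyl)-7-oxabicyclo[2.2.1]hept-5-en-2-ol | O1[C@H]2[C@@](O)(CO)[C@@H](O[Si](C)(C)C(C)(C)C)[C@@H]1C=C2
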